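A small charge of J, 0.10 mM, had turned X into Z in two earlier runs, amber and blue, and I had to foretell a flask with twice amber's X at the same Q and J.

all flasks: J 0.10 mM
- amber: X 0.025 M; Q 0.055 M; run made earlier
- blue: X 0.038 M; Q 0.055 M; run made earlier
- flask: X 0.050 M; Q 0.0550 M; time 15 min

- amber (time / min: Z / %, X / %): 1.00: 18.9, 81.3; 3.00: 44.5, 55.7; 5.00: 57.1, 43.2; 8.00: 61.5, 37.6; 12.0: 63.1, 36.6; 15.0: 63.6, 36.0
- blue (time / min: Z / %, X / %): 2.50: 26.4, 73.4; 5.00: 37.6, 61.8; 8.00: 41.6, 58.5; 10.0: 42.4, 57.3; 12.0: 42.1, 57.9; 15.0: 41.7, 57.2

(each reading ± 0.3 percentage points)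



- amount of Z in percent of the X charged, at 1.5 min, 5.0 min, 10 min and 15 min

I worked in concentration, not percent. Amber levelled off at 63.6% of 0.025 M, which is 15.9 mM; I carried that reading as the ceiling, the concentration of Z at which a run with this Q and this J stops. At 5.00 min amber and blue held about the same Z, 14.3 mM and 14.3 mM, from different charges of X.

Then I set out the time scales. The first rung was the turnover: amber's first minute of Z over its J gave on average about 0.0212 min per turnover. The next rung came from the fraction of the ceiling still unmade, which in amber at 3.00 min was 0.300, so that fraction halved about every 1.73 min, a longer time than a turnover. The run itself, 15 min, was the longest rung, and at that pace the fraction left would be 0.244% by its end. So I expected the flask to reach the ceiling within the run, which over its 0.050 M of X is 31.8%.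

The forecast gave 13.6%, 28.6%, 31.8% and 32% at the asked times, reasoning that “Q and J are unchanged in the flask”. Its last point stands 0.2 percentage points above my 31.8%.

The flask gave 13.7%, 28.9%, 32.2% and 32.4%.

    X + J → E (k = 32100 L mol⁻¹ min⁻¹)
    Q + E ⇌ G (K = 50.9 L mol⁻¹, k = 3330 L mol⁻¹ min⁻¹)
    G ⇌ D (K = 90.2, k = 172 min⁻¹)
    D → J + Z (k = 214 min⁻¹)
    Q → L (k = 0.346 min⁻¹)

The forecast held. At 15 min the flask's Z was 16.2 mM, which is 0.300 mM above the ceiling. Q, the limiting reagent, was down to 0.0235% of its charge by then, and L stood at 0.0388 M. Over blue's 0.038 M of X the ceiling gives 41.8%, and blue read 41.7% at 15.0 min.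

(The earlier runs and the new flask stem from a simulated flask with constants of no real substance; scatter was added.)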